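The dihydrofuran ring is cut at C3–C3a and O1–C7a. The feature exploited is that O1 and C3 sit on neighbouring carbons C7a and C3a of ring A, directly beside the oxygen-bearing C7: the ipso/ortho pattern of a 2-alkoxyaryl iodide. One palladium/norbornene annulation joins that iodide (iodine on C7a, OMOM on C7, free C3a–H) to an enantiopure trans-3-arylglycidyl ether; C3 is attacked with inversion and the epoxide oxygen closes onto C7a, giving the cis-2,3-disubstituted ring. The epoxide is redesigned for this step: mesylates on the biaryl phenols keep C3 from ionising, a trityl ether cannot migrate, and aryl chlorides stand in for two allyl groups.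

Key step: step 10

Remarks on the chemistry:
- Atom labels (O1, C2, C3, C3a, C4–C7, C7a) are those of the 2,3-dihydrobenzofuran of the target. Ring A is its benzo ring, ring B the aryl group on C3, ring C the outer ring of the biaryl, ring D the aryloxy ring on C6.
- Abbreviations: MOM = methoxymethyl, Ms = methanesulfonyl, Tr = triphenylmethyl. BiAr-Cl = 5'-chloro-2',6-bis(methanesulfonyloxy)biphenyl-3-yl: ring B is attached through C3 and carries OMs on C6 (para to the point of attachment, ortho to the biaryl bond); ring C carries OMs on C2' and Cl on C5'. BiAr-allyl is the same group with allyl in place of Cl.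
- Assumption: catalytic organopalladium and organocopper species are discussed in the Why lines and carry no numbers; stoichiometric intermediates that form and react on in the flask are numbered.

Step 1
Reactants: 1 catechol
Product: 2 2-(methoxymethoxy)phenol
Conditions: NaH (1.0 equiv), MOMCl (1.0 equiv), catechol (1.5 equiv), THF/DMF, 0 °C to rt
Reagents that add atoms: chloromethyl methyl ether, COCCl
Why: Williamson-type O-alkylation of the catechol monoanion with an α-chloro ether, in which one equivalent of base and excess diol should keep the second hydroxyl free for the next step.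

Step 2
Reactants: 2 2-(methoxymethoxy)phenol; 3 1-chloro-4-iodobenzene
Product: 4 1-(4-chlorophenoxy)-2-(methoxymethoxy)benzene
Conditions: CuI (10 mol%), picolinic acid (20 mol%), K3PO4 (2 equiv), DMSO, 85 °C
Reagents that add atoms: none
Why: Copper-catalysed Ullmann diaryl ether synthesis, in which the C–I bond of 3 reacts far faster than its C–Cl bond and no oxidant is present that could attack the electron-rich phenol.

Step 3
Reactants: 4 1-(4-chlorophenoxy)-2-(methoxymethoxy)benzene
Product: 6 1-(4-chlorophenoxy)-3-iodo-2-(methoxymethoxy)benzene, via aryllithium 5 (not isolated)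
Conditions: n-BuLi (1.1 equiv), TMEDA, THF, −78 to −30 °C; then I2, −78 °C
Reagents that add atoms: iodine, II
Why: Directed ortho-metalation followed by iodination, in which the MOM acetal chelates lithium and has only one free ortho position, while the weaker aryloxy director and the C–Cl bond should not compete at low temperature.

Step 4
Reactants: 7 3-bromo-4-hydroxybenzaldehyde; 8 5-chloro-2-hydroxyphenylboronic acid
Product: 9 3-(5-chloro-2-hydroxyphenyl)-4-hydroxybenzaldehyde
Conditions: Pd(PPh3)4 (3 mol%), Na2CO3 (aq., 2 M), DME, 85 °C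
Reagents that add atoms: none
Why: Suzuki–Miyaura coupling, in which Pd(PPh3)4 inserts into the C–Br bond and leaves the C–Cl bond alone, and both phenols are carried as phenoxides in aqueous carbonate.

Step 5
Reactants: 9 3-(5-chloro-2-hydroxyphenyl)-4-hydroxybenzaldehyde
Product: 10 5'-chloro-5-formylbiphenyl-2,2'-diyl dimethanesulfonate
Conditions: MsCl (2.4 equiv), Et3N (3 equiv), CH2Cl2, 0 °C
Reagents that add atoms: methanesulfonyl chloride, CS(=O)(=O)Cl
Why: Sulfonylation of both phenols, which turns the oxygen para to the future C3 from a donor into an acceptor and gives a group that should survive hydride, titanium, base and triarylphosphine–palladium conditions.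

Step 6
Reactants: 10 5'-chloro-5-formylbiphenyl-2,2'-diyl dimethanesulfonate
Product: 11 ethyl (E)-3-(BiAr-Cl)prop-2-enoate
Conditions: (EtO)2P(O)CH2CO2Et, NaH, THF, 0 °C to rt
Reagents that add atoms: triethyl phosphonoacetate, CCOC(=O)CP(=O)(OCC)OCC
Why: Horner–Wadsworth–Emmons olefination of an aryl aldehyde with a stabilised phosphonate anion, which should give the E-enoate under thermodynamic control of the elimination.

Step 7
Reactants: 11 ethyl (E)-3-(BiAr-Cl)prop-2-enoate
Product: 12 (E)-3-(BiAr-Cl)prop-2-en-1-ol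
Conditions: i-Bu2AlH (2.3 equiv), CH2Cl2, −78 °C
Reagents that add atoms: none
Why: 1,2-Reduction of the conjugated ester to the allylic alcohol by an electrophilic aluminium hydride, which should leave the alkene geometry and the aryl sulfonates untouched at low temperature.

Step 8
Reactants: 12 (E)-3-(BiAr-Cl)prop-2-en-1-ol
Product: 13 [(2S,3S)-3-(BiAr-Cl)oxiran-2-yl]methanol
Conditions: Ti(Oi-Pr)4 (10 mol%), L-(+)-DIPT (12 mol%), t-BuOOH (2 equiv), 4 Å MS, CH2Cl2, −20 °C
Reagents that add atoms: tert-butyl hydroperoxide, CC(C)(C)OO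
Why: Sharpless asymmetric epoxidation, in which the titanium–L-(+)-tartrate complex delivers oxygen to one face of the E-allylic alcohol and sets C2 and C3 as the (2S,3S)-trans-epoxide, the electron-poor ring B keeping the benzylic epoxide from opening under the Lewis acidic conditions.

Step 9
Reactants: 13 [(2S,3S)-3-(BiAr-Cl)oxiran-2-yl]methanol
Product: 14 (2S,3S)-3-(BiAr-Cl)-2-[(trityloxy)methyl]oxirane
Conditions: TrCl (1.2 equiv), Et3N, DMAP (cat.), CH2Cl2, rt
Reagents that add atoms: trityl chloride, ClC(c1ccccc1)(c1ccccc1)c1ccccc1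
Why: Tritylation of the primary alcohol under basic conditions, which blocks Payne rearrangement and gives a bulky, acid-labile ether that cannot migrate to a neighbouring alkoxide.

Step 10
Reactants: 6 1-(4-chlorophenoxy)-3-iodo-2-(methoxymethoxy)benzene; 14 (2S,3S)-3-(BiAr-Cl)-2-[(trityloxy)methyl]oxirane
Product: 15 (2R,3S)-3-(BiAr-Cl)-6-(4-chlorophenoxy)-7-(methoxymethoxy)-2-[(trityloxy)methyl]-2,3-dihydrobenzofuran
Conditions: Pd(OAc)2 (10 mol%), tri(2-furyl)phosphine (22 mol%), norbornene (2 equiv), Cs2CO3 (2.5 equiv), 14 (1.3 equiv), MeCN, 80 °C, Ar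
Reagents that add atoms: none
Why: Proposed new method: zerovalent palladium adds to the C–I bond of 6, norbornene inserts and C3a–H is palladated to give the aryl–norbornyl palladacycle of divalent palladium, which attacks the epoxide of 14 at benzylic C3 anti to the C3–O bond (SN2-type oxidative addition to tetravalent palladium); reductive elimination forms C3–C3a and norbornene is then expelled by β-carbon elimination. The closest known reaction type is the palladium/norbornene ortho-alkylation/ipso-etherification of 2-substituted aryl iodides with terminal epoxides, which are opened at CH2, supported by Catellani alkylations with secondary alkyl iodides that go with inversion; opening a 2,3-disubstituted aryl epoxide at its benzylic carbon has not been shown. The dihydrofuran ring closes by C–O reductive elimination from the six-membered aryl(alkoxo)palladium chelate, the C2 alkoxide replacing palladium at the ipso carbon C7a (a 5-exo-type closure forming O1–C7a). C2 keeps its C–O bond and hence its Sharpless-derived configuration, while C3 is set by the stereospecific inversion, so the (2S,3S)-trans-epoxide should map onto the (2R,3S)-cis product. The step needs C3 over C2 regioselectivity and clean SN2 character: C3 is benzylic whereas C2 is shielded and inductively deactivated by CH2OTr, the para mesylate makes ring B too electron-poor for ionisation or a Meinwald shift at C3, and trityl, unlike a silyl group, cannot migrate to the new alkoxide. Site selectivity on ring A follows from the C7 OMOM group, which occupies the second ortho position so that only C3a–H is functionalised, and tri(2-furyl)phosphine should leave the aryl chlorides and mesylates untouched.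

Step 11
Reactants: 15 (2R,3S)-3-(BiAr-Cl)-6-(4-chlorophenoxy)-7-(methoxymethoxy)-2-[(trityloxy)methyl]-2,3-dihydrobenzofuran
Product: 16 (2R,3S)-6-(4-allylphenoxy)-3-(BiAr-allyl)-7-(methoxymethoxy)-2-[(trityloxy)methyl]-2,3-dihydrobenzofuran
Conditions: allylSnBu3 (2.6 equiv), Pd2(dba)3 (3 mol%), P(t-Bu)3 (12 mol%), CsF (4.5 equiv), dioxane, 100 °C
Reagents that add atoms: allyltributylstannane, C=CC[Sn](CCCC)(CCCC)CCCC
Why: Twofold Stille coupling of unactivated aryl chlorides, made possible by the bulky electron-rich phosphine and fluoride activation of tin, on a substrate that has no free hydroxyl group and whose mesylates this ligand should not activate.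

Step 12
Reactants: 16 (2R,3S)-6-(4-allylphenoxy)-3-(BiAr-allyl)-7-(methoxymethoxy)-2-[(trityloxy)methyl]-2,3-dihydrobenzofuran
Product: 17 (2R,3S)-6-(4-allylphenoxy)-3-(BiAr-allyl)-2-(hydroxymethyl)-2,3-dihydrobenzofuran-7-ol
Conditions: HCl (conc., cat.), MeOH/THF, 40 °C
Reagents that add atoms: none
Why: Acid-catalysed methanolysis of the aryl MOM acetal and of the trityl ether in one operation, under conditions that aryl mesylates, allyl groups and the dihydrobenzofuran should tolerate.

Step 13
Reactants: 17 (2R,3S)-6-(4-allylphenoxy)-3-(BiAr-allyl)-2-(hydroxymethyl)-2,3-dihydrobenzofuran-7-ol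
Product: 18 (2R,3S)-7-(allyloxy)-6-(4-allylphenoxy)-3-(BiAr-allyl)-2-(hydroxymethyl)-2,3-dihydrobenzofuran
Conditions: allyl bromide (1.2 equiv), K2CO3, acetone, 50 °C
Reagents that add atoms: allyl bromide, C=CCBr
Why: Williamson etherification that is selective for the only free phenol, because carbonate deprotonates the C7 phenol but not the primary alcohol.

Step 14
Reactants: 18 (2R,3S)-7-(allyloxy)-6-(4-allylphenoxy)-3-(BiAr-allyl)-2-(hydroxymethyl)-2,3-dihydrobenzofuran
Product: 21 (2R,3S)-4-allyl-6-(4-allylphenoxy)-3-(BiAr-allyl)-2-(hydroxymethyl)-2,3-dihydrobenzofuran-7-ol, via ortho-dienone 19 (not isolated), via para-dienone 20 (not isolated)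
Conditions: N,N-diethylaniline, 190 °C, sealed tube, Ar
Reagents that add atoms: none
Why: Thermal para-Claisen rearrangement, in which both ortho positions of the C7 allyl ether (C6 and C7a) are blocked, so the [3,3] shift to the ortho-dienone is followed by a Cope [3,3] shift to C4 and tautomerisation to the phenol, with no stereocentre touched.

Step 15
Reactants: 21 (2R,3S)-4-allyl-6-(4-allylphenoxy)-3-(BiAr-allyl)-2-(hydroxymethyl)-2,3-dihydrobenzofuran-7-ol
Product: 22 Magnolignan H
Conditions: NaOH (aq., 2 M), MeOH/THF, 55 °C, Ar; then aq. NH4Cl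
Reagents that add atoms: none
Why: Hydroxide-induced cleavage of the two aryl methanesulfonates at the S–O bond (sulfene-type E1cB or attack at sulfur), mild enough that the allyl groups and the cis-dihydrobenzofuran should survive under argon.

Compound list
1 | catechol | Oc1ccccc1O | starting material
2 | 2-(methoxymethoxy)phenol | COCOc1ccccc1O | intermediate
3 | 1-chloro-4-iodobenzene | Clc1ccc(I)cc1 | starting material
4 | 1-(4-chlorophenoxy)-2-(methoxymethoxy)benzene | COCOc1ccccc1Oc1ccc(Cl)cc1 | intermediate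
5 | [3-(4-chlorophenoxy)-2-(methoxymethoxy)phenyl]lithium (not isolated) | [Li]c1cccc(Oc2ccc(Cl)cc2)c1OCOC | intermediate
6 | 1-(4-chlorophenoxy)-3-iodo-2-(methoxymethoxy)benzene | COCOc1c(I)cccc1Oc1ccc(Cl)cc1 | intermediate
7 | 3-bromo-4-hydroxybenzaldehyde | O=Cc1ccc(O)c(Br)c1 | starting material
8 | 5-chloro-2-hydroxyphenylboronic acid | OB(O)c1cc(Cl)ccc1O | starting material
9 | 3-(5-chloro-2-hydroxyphenyl)-4-hydroxybenzaldehyde | O=Cc1ccc(O)c(-c2cc(Cl)ccc2O)c1 | intermediate
10 | 5'-chloro-5-formylbiphenyl-2,2'-diyl dimethanesulfonate | O=Cc1ccc(OS(C)(=O)=O)c(-c2cc(Cl)ccc2OS(C)(=O)=O)c1 | intermediate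
11 | ethyl (E)-3-{5'-chloro-2',6-bis[(methylsulfonyl)oxy]biphenyl-3-yl}prop-2-enoate | CCOC(=O)/C=C/c1ccc(OS(C)(=O)=O)c(-c2cc(Cl)ccc2OS(C)(=O)=O)c1 | intermediate
12 | (E)-3-{5'-chloro-2',6-bis[(methylsulfonyl)oxy]biphenyl-3-yl}prop-2-en-1-ol | OC/C=C/c1ccc(OS(C)(=O)=O)c(-c2cc(Cl)ccc2OS(C)(=O)=O)c1 | intermediate
13 | [(2S,3S)-3-{5'-chloro-2',6-bis[(methylsulfonyl)oxy]biphenyl-3-yl}oxiran-2-yl]methanol (trans) | O1[C@@H](CO)[C@@H]1c1ccc(OS(C)(=O)=O)c(-c2cc(Cl)ccc2OS(C)(=O)=O)c1 | intermediate
14 | (2S,3S)-3-{5'-chloro-2',6-bis[(methylsulfonyl)oxy]biphenyl-3-yl}-2-[(trityloxy)methyl]oxirane (trans) | O1[C@@H](COC(c2ccccc2)(c2ccccc2)c2ccccc2)[C@@H]1c1ccc(OS(C)(=O)=O)c(-c2cc(Cl)ccc2OS(C)(=O)=O)c1 | intermediate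
15 | (2R,3S)-3-{5'-chloro-2',6-bis[(methylsulfonyl)oxy]biphenyl-3-yl}-6-(4-chlorophenoxy)-7-(methoxymethoxy)-2-[(trityloxy)methyl]-2,3-dihydrobenzofuran (cis) | Clc1ccc(Oc2ccc3c(c2OCOC)O[C@@H](COC(c2ccccc2)(c2ccccc2)c2ccccc2)[C@H]3c2ccc(OS(C)(=O)=O)c(-c3cc(Cl)ccc3OS(C)(=O)=O)c2)cc1 | intermediate
16 | (2R,3S)-3-{5'-allyl-2',6-bis[(methylsulfonyl)oxy]biphenyl-3-yl}-6-(4-allylphenoxy)-7-(methoxymethoxy)-2-[(trityloxy)methyl]-2,3-dihydrobenzofuran | C=CCc1ccc(Oc2ccc3c(c2OCOC)O[C@@H](COC(c2ccccc2)(c2ccccc2)c2ccccc2)[C@H]3c2ccc(OS(C)(=O)=O)c(-c3cc(CC=C)ccc3OS(C)(=O)=O)c2)cc1 | intermediate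
17 | (2R,3S)-3-{5'-allyl-2',6-bis[(methylsulfonyl)oxy]biphenyl-3-yl}-6-(4-allylphenoxy)-2-(hydroxymethyl)-2,3-dihydrobenzofuran-7-ol | C=CCc1ccc(Oc2ccc3c(c2O)O[C@@H](CO)[C@H]3c2ccc(OS(C)(=O)=O)c(-c3cc(CC=C)ccc3OS(C)(=O)=O)c2)cc1 | intermediate
18 | (2R,3S)-7-(allyloxy)-3-{5'-allyl-2',6-bis[(methylsulfonyl)oxy]biphenyl-3-yl}-6-(4-allylphenoxy)-2-(hydroxymethyl)-2,3-dihydrobenzofuran | C=CCc1ccc(Oc2ccc3c(c2OCC=C)O[C@@H](CO)[C@H]3c2ccc(OS(C)(=O)=O)c(-c3cc(CC=C)ccc3OS(C)(=O)=O)c2)cc1 | intermediate
19 | ortho-dienone: (2R,3S)-6-allyl-6-(4-allylphenoxy)-3-(BiAr-allyl)-2-(hydroxymethyl)-2,3-dihydrobenzofuran-7(6H)-one, C6 unspecified (not isolated) | C=CCc1ccc(OC2(CC=C)C=CC3=C(C2=O)O[C@@H](CO)[C@H]3c2ccc(OS(C)(=O)=O)c(-c3cc(CC=C)ccc3OS(C)(=O)=O)c2)cc1 | intermediate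
20 | para-dienone: (2R,3S)-4-allyl-6-(4-allylphenoxy)-3-(BiAr-allyl)-2-(hydroxymethyl)-3,4-dihydrobenzofuran-7(2H)-one, C4 unspecified (not isolated) | C=CCc1ccc(OC2=CC(CC=C)C3=C(C2=O)O[C@@H](CO)[C@H]3c2ccc(OS(C)(=O)=O)c(-c3cc(CC=C)ccc3OS(C)(=O)=O)c2)cc1 | intermediate
21 | (2R,3S)-4-allyl-3-{5'-allyl-2',6-bis[(methylsulfonyl)oxy]biphenyl-3-yl}-6-(4-allylphenoxy)-2-(hydroxymethyl)-2,3-dihydrobenzofuran-7-ol | C=CCc1ccc(Oc2cc(CC=C)c3c(c2O)O[C@@H](CO)[C@H]3c2ccc(OS(C)(=O)=O)c(-c3cc(CC=C)ccc3OS(C)(=O)=O)c2)cc1 | intermediate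
22 | Magnolignan H, (2R,3S)-4-allyl-3-(5'-allyl-2',6-dihydroxybiphenyl-3-yl)-6-(4-allylphenoxy)-2-(hydroxymethyl)-2,3-dihydrobenzofuran-7-ol (cis) | C=CCc1ccc(Oc2cc(CC=C)c3c(c2O)O[C@@H](CO)[C@H]3c2ccc(O)c(-c3cc(CC=C)ccc3O)c2)cc1 | target

Total step count: 15.
Longest linear sequence: 12 steps (steps 4 to 15, from 7 and 8 to 22); the three-step iodide branch (steps 1 to 3) joins at step 10.

Steps most likely to fail

1. Step 10. The palladacycle may be too slow in its SN2-type oxidative addition at a secondary benzylic carbon of a 2,3-disubstituted epoxide. Zerovalent palladium could then isomerise the epoxide to a carbonyl compound, or the aryl iodide could be consumed in norbornene-derived side reactions. Attack at C2 or partial ionisation at C3 would erode regio- and stereochemical fidelity. The fallback uses known chemistry and makes the two bonds in separate steps; it sets out from 4 (with epoxide 14) and returns to the route at 15. Aryllithium 5, generated as in step 3, would be quenched with BrCCl2CCl2Br to give 1-bromo-3-(4-chlorophenoxy)-2-(methoxymethoxy)benzene F1. Iodination with N-iodosuccinimide in hexafluoroisopropanol should go para to the aryloxy group, because the MOM oxygen is flanked on both sides and twisted out of conjugation as in 1,2,3-trioxygenated benzenes, and give 2-bromo-4-(4-chlorophenoxy)-1-iodo-3-(methoxymethoxy)benzene F2. Iodine–magnesium exchange with i-PrMgCl·LiCl at −40 °C would give [2-bromo-4-(4-chlorophenoxy)-3-(methoxymethoxy)phenyl]magnesium chloride F3 (not isolated). With catalytic CuI this should open 14 at benzylic C3 with inversion, the established behaviour of trans-3-arylglycidyl ethers towards arylmagnesium/copper reagents, to give (2R,3S)-3-[2-bromo-4-(4-chlorophenoxy)-3-(methoxymethoxy)phenyl]-3-(BiAr-Cl)-1-(trityloxy)propan-2-ol F4. Copper-catalysed intramolecular O-arylation (CuI, 1,10-phenanthroline, Cs2CO3, toluene, 110 °C) would then close O1–C7a with retention at C2 and give 15.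

2. Step 11. Oxidative addition into the electron-rich chloride of ring D may stall and leave mono-allylated material, and palladium hydride species may move the new double bonds into conjugation with the arenes. The fallback reverses the polarity of the coupling; it sets out from 15 and returns at 16. Miyaura borylation of both chlorides (Pd2(dba)3, XPhos, B2pin2, KOAc, dioxane, 100 °C; aryl mesylates are poor substrates for this ligand) would give the bis(pinacolboronate) F5. Coupling of F5 with allyl bromide (Pd(PPh3)4, K2CO3, THF/H2O, 60 °C) proceeds through an allylpalladium electrophile and so avoids a long-lived aryl–palladium–allyl stage at high temperature.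

3. Step 14. The Cope relay from the ortho-dienone into C4, which lies next to the crowded C3a/C3-aryl region, may be slow, so that the dienone decomposes by loss of the allyl group or by other thermal pathways. The fallback installs the C4 allyl group by electrophilic substitution and cross-coupling instead of sigmatropic shifts; it sets out from 15 and returns at 21. Acidic methanolysis as in step 12 would give (2R,3S)-3-(BiAr-Cl)-6-(4-chlorophenoxy)-2-(hydroxymethyl)-2,3-dihydrobenzofuran-7-ol F6. N-Bromosuccinimide at low temperature should brominate C4, the position para to the free C7 hydroxyl whose two ortho positions are blocked, and give the 4-bromo compound F7. A threefold Stille allylation of the aryl bromide and both aryl chlorides under the conditions of step 11 would then deliver 21.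

Further compounds
F1 | step 10 | 1-bromo-3-(4-chlorophenoxy)-2-(methoxymethoxy)benzene | COCOc1c(Br)cccc1Oc1ccc(Cl)cc1
F2 | step 10 | 2-bromo-4-(4-chlorophenoxy)-1-iodo-3-(methoxymethoxy)benzene | COCOc1c(Br)c(I)ccc1Oc1ccc(Cl)cc1
F3 | step 10 | [2-bromo-4-(4-chlorophenoxy)-3-(methoxymethoxy)phenyl]magnesium chloride (not isolated) | Cl[Mg]c1ccc(Oc2ccc(Cl)cc2)c(OCOC)c1Br
F4 | step 10 | (2R,3S)-3-[2-bromo-4-(4-chlorophenoxy)-3-(methoxymethoxy)phenyl]-3-{5'-chloro-2',6-bis[(methylsulfonyl)oxy]biphenyl-3-yl}-1-(trityloxy)propan-2-ol | O[C@@H](COC(c1ccccc1)(c1ccccc1)c1ccccc1)[C@H](c1ccc(Oc2ccc(Cl)cc2)c(OCOC)c1Br)c1ccc(OS(C)(=O)=O)c(-c2cc(Cl)ccc2OS(C)(=O)=O)c1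
F5 | step 11 | bis(pinacolboronate) of 15, with Bpin in place of both chlorines | CC1(C)OB(OC1(C)C)c1ccc(Oc2ccc3c(c2OCOC)O[C@@H](COC(c2ccccc2)(c2ccccc2)c2ccccc2)[C@H]3c2ccc(OS(C)(=O)=O)c(-c3cc(B4OC(C)(C)C(C)(C)O4)ccc3OS(C)(=O)=O)c2)cc1
F6 | step 14 | (2R,3S)-3-{5'-chloro-2',6-bis[(methylsulfonyl)oxy]biphenyl-3-yl}-6-(4-chlorophenoxy)-2-(hydroxymethyl)-2,3-dihydrobenzofuran-7-ol | Clc1ccc(Oc2ccc3c(c2O)O[C@@H](CO)[C@H]3c2ccc(OS(C)(=O)=O)c(-c3cc(Cl)ccc3OS(C)(=O)=O)c2)cc1
F7 | step 14 | (2R,3S)-4-bromo-3-{5'-chloro-2',6-bis[(methylsulfonyl)oxy]biphenyl-3-yl}-6-(4-chlorophenoxy)-2-(hydroxymethyl)-2,3-dihydrobenzofuran-7-ol | Clc1ccc(Oc2cc(Br)c3c(c2O)O[C@@H](CO)[C@H]3c2ccc(OS(C)(=O)=O)c(-c3cc(Cl)ccc3OS(C)(=O)=O)c2)cc1
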